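The target is a 1-aryltetralin whose C1 is bonded both to C8a of ring A, ortho to the C8 hydroxyl, and to the guaiacyl ring at the carbon para to its hydroxyl. C1 is therefore traced back to one aldehyde carbon that is arylated twice. In one flask phenylboronic acid tethers this aldehyde to O8 and delivers it to C8a, closing ring B as a benzodioxaborin; BF3·OEt2 then opens it to an o-quinone methide, which guaiacol captures trans to the C2 substituent. The precursor is the acyclic (2R,3R)-butanal 17 with two benzyloxymethyl groups, a benzyl ether on O7 and a free phenol at O8.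

Key step: step 14

Remarks on the chemistry

- Tetralin numbering is used throughout, also for the acyclic carbons that end up in the ring: C1 aryl methine, C2 and C3 carrying the CH2O groups, C4 benzylic CH2, C6 OMe, O7 and O8 the oxygens on C7 and C8.
- Assumption: in step 4 the ligand antipode is the one that gives the R acid; its hand is fixed by one test hydrogenation and is not asserted here.
- The configurations were checked against one another: target and 21 are (1S,2R,3R), precursor 17 is (2R,3R). The trans lactone 11 maps onto the 2,3-trans tetralin because the hydroxymethyl carbon, not the lactone carbonyl, becomes C1.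
- Design of the precursor, point 1: after the lactone is opened, the two CH2O arms on C2 differ only in their protecting groups. A silyl or acyl group could move between them under alkoxide conditions and so invert C2. The arm that becomes C1 is therefore carried as a trityl ether.
- Design of the precursor, point 2: O8 is freed last, from an allyl ether and by palladium catalysis. Acid on the phenol aldehyde would start an untemplated ring closure at C5. The allyl group is put on only after the hydrogenation, which it would not survive; until then O8 is a methoxymethyl ether.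

Step 1
Reactants: 1 5-hydroxyvanillin (3,4-dihydroxy-5-methoxybenzaldehyde)
Product: 2 4-(benzyloxy)-3-hydroxy-5-methoxybenzaldehyde
Conditions: BnBr (1.05 equiv), NaHCO3, DMF, 40 °C
Reagents that add atoms: benzyl bromide, BrCc1ccccc1
Why: Williamson etherification with a weak base should touch only the more acidic 4-OH, whose phenoxide is conjugated with the para formyl group, so the future O7 is benzylated and the future O8 stays free.

Step 2
Reactants: 2 4-O-benzyl aldehyde
Product: 3 4-(benzyloxy)-3-methoxy-5-(methoxymethoxy)benzaldehyde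
Conditions: MOMCl, iPr2NEt, CH2Cl2, 0 °C → rt
Reagents that add atoms: chloromethyl methyl ether, COCCl
Why: O-alkylation of the remaining phenol to its methoxymethyl acetal gives a group that withstands alkoxide, hydrogenation and borohydride and is lost in the acidic lactonisation of step 5.

Step 3
Reactants: 3 protected aldehyde; 4 dimethyl succinate
Product: 5 (E)-4-[4-(benzyloxy)-3-methoxy-5-(methoxymethoxy)phenyl]-3-(methoxycarbonyl)but-3-enoic acid
Conditions: NaOMe, MeOH, reflux; then cold 1 M HCl to pH 3
Reagents that add atoms: none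
Why: The Stobbe condensation runs through a paraconate lactone whose base-induced ring opening should deliver the E half-ester with the free acid on the CH2 arm.

Step 4
Reactants: 5 E half-ester
Product: 6 (R)-4-[4-(benzyloxy)-3-methoxy-5-(methoxymethoxy)phenyl]-3-(methoxycarbonyl)butanoic acid
Conditions: [Rh(cod)2]BF4 (1 mol %), Et-DuPHOS (antipode giving the R acid), H2 (5 bar), NaOMe (10 mol %), MeOH, rt
Reagents that add atoms: none
Why: Rhodium–bisphosphine asymmetric hydrogenation of an itaconate-type half-ester, in which carboxylate and alkene chelate the metal and the ligand selects the alkene face, sets the stereocentre that becomes C3 (R).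

Step 5
Reactants: 6 R half-ester
Product: 9 (R)-4-{[4-(benzyloxy)-3-hydroxy-5-methoxyphenyl]methyl}dihydrofuran-2(3H)-one, via hydroxy acid 7 (not isolated), via MOM lactone 8 (not isolated)
Conditions: KOH (1 equiv), EtOH; CaCl2, NaBH4, 0 °C → rt; then 3 M HCl, MeOH, 50 °C
Reagents that add atoms: none
Why: Ca(BH4)2 reduces the methyl ester but not the carboxylate, and methanolic HCl then closes the γ-lactone and cleaves the aryl methoxymethyl acetal, the stereocentre being no longer α to a carbonyl after the reduction.

Step 6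
Reactants: 9 phenolic lactone
Product: 10 (R)-4-{[3-(allyloxy)-4-(benzyloxy)-5-methoxyphenyl]methyl}dihydrofuran-2(3H)-one
Conditions: allyl bromide, K2CO3, acetone, 50 °C
Reagents that add atoms: allyl bromide, C=CCBr
Why: Williamson etherification of the only acidic OH installs an allyl ether that survives LiN(iPr)2, LiAlH4, NaH and dilute acid and can be removed later under palladium catalysis.

Step 7
Reactants: 10 allyl ether lactone
Product: 11 (3S,4R)-4-{[3-(allyloxy)-4-(benzyloxy)-5-methoxyphenyl]methyl}-3-(hydroxymethyl)dihydrofuran-2(3H)-one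
Conditions: LiN(iPr)2 (LDA), THF, −78 °C; CH2O gas (cracked paraformaldehyde), −78 → −40 °C; AcOH
Reagents that add atoms: formaldehyde, C=O
Why: Aldol addition of the lactone lithium enolate to formaldehyde should occur on the enolate face opposite the C4 arylmethyl group, which sets the α-stereocentre (later C2) trans to it.

Step 8
Reactants: 11 hydroxymethyl lactone
Product: 12 (3S,4R)-4-{[3-(allyloxy)-4-(benzyloxy)-5-methoxyphenyl]methyl}-3-[(trityloxy)methyl]dihydrofuran-2(3H)-one
Conditions: TrCl, Et3N, DMAP (cat.), CH2Cl2, rt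
Reagents that add atoms: trityl chloride, ClC(c1ccccc1)(c1ccccc1)c1ccccc1
Why: Tritylation of the primary alcohol marks the arm that becomes C1 with an ether that cannot shift to the neighbouring hydroxymethyl arm once the lactone is opened.

Step 9
Reactants: 12 trityl ether lactone
Product: 13 (2R,3R)-2-{[3-(allyloxy)-4-(benzyloxy)-5-methoxyphenyl]methyl}-3-[(trityloxy)methyl]butane-1,4-diol
Conditions: LiAlH4, THF, 0 °C
Reagents that add atoms: none
Why: Hydride reduction opens the lactone to the 1,4-diol, turning the former carbonyl carbon into the hydroxymethyl group on C2 without touching either stereocentre.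

Step 10
Reactants: 13 diol
Product: 14 (2R,3R)-1-[3-(allyloxy)-4-(benzyloxy)-5-methoxyphenyl]-4-(benzyloxy)-2-[(benzyloxy)methyl]-3-[(trityloxy)methyl]butane
Conditions: NaH, BnBr, THF/DMF, 0 °C → rt
Reagents that add atoms: benzyl bromide, BrCc1ccccc1
Why: Double Williamson etherification of the two primary alkoxides should be clean because no group in the molecule can migrate or eliminate under these conditions.

Step 11
Reactants: 14 trityl ether
Product: 15 (2S,3R)-4-[3-(allyloxy)-4-(benzyloxy)-5-methoxyphenyl]-2,3-bis[(benzyloxy)methyl]butan-1-ol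
Conditions: TsOH·H2O (cat.), MeOH/CH2Cl2, rt
Reagents that add atoms: none
Why: Acid-catalysed SN1 solvolysis of the trityl ether, with methanol trapping the trityl cation, frees the primary alcohol while benzyl and allyl ethers stay intact.

Step 12
Reactants: 15 primary alcohol
Product: 16 (2R,3R)-4-[3-(allyloxy)-4-(benzyloxy)-5-methoxyphenyl]-2,3-bis[(benzyloxy)methyl]butanal
Conditions: Dess–Martin periodinane, pyridine, CH2Cl2, 0 °C → rt
Reagents that add atoms: none
Why: Dess–Martin oxidation gives the aldehyde under buffered, non-enolising conditions that should keep the adjacent C2 stereocentre, while the allyl ether shields the electron-rich phenol from the oxidant.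

Step 13
Reactants: 16 allyl-protected aldehyde
Product: 17 (2R,3R)-4-[4-(benzyloxy)-3-hydroxy-5-methoxyphenyl]-2,3-bis[(benzyloxy)methyl]butanal
Conditions: Pd(PPh3)4 (5 mol %), p-TolSO2Na, AcOH, THF, rt
Reagents that add atoms: none
Why: Palladium-catalysed allyl transfer of the Tsuji–Trost type from the aryl ether to the sulfinate releases the phenol in an acetate-buffered medium, which should spare the epimerisable β-benzyloxy aldehyde.

Step 14
Reactants: 17 phenol aldehyde; 18 guaiacol (2-methoxyphenol)
Product: 21 4-{(1S,2R,3R)-7-(benzyloxy)-2,3-bis[(benzyloxy)methyl]-8-hydroxy-6-methoxy-1,2,3,4-tetrahydronaphthalen-1-yl}-2-methoxyphenol, via benzodioxaborin 19 (not isolated), via o-quinone methide 20 (not isolated)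
Conditions: PhB(OH)2 (1.1 equiv), EtCO2H (0.2 equiv), toluene, 80 °C, 4 Å sieves; then CH2Cl2, 18 (5 equiv), BF3·OEt2 (1.5 equiv), −78 → 0 °C; aq. NaHCO3
Reagents that add atoms: phenylboronic acid, OB(O)c1ccccc1 (its B–Ph unit is held only in 19 and is given back on work-up)
Why: PhB(OH)2 esterifies O8, the boron binds the aldehyde oxygen and C8a attacks C1 through a six-membered cyclic transition state (6-exo-trig closure of ring B), after which the C1 alkoxide closes the transient dioxaborin ring on boron to give 19. This is the boronic-acid-templated ortho-hydroxyalkylation of phenols by aldehydes, here run within one molecule, followed by the known Lewis-acid opening of benzodioxaborins to o-quinone methides and their Friedel–Crafts capture by electron-rich arenes. BF3·OEt2 ionises the benzylic C1–O bond to give 20, guaiacol attacks C1 through its carbon para to OH, and ring A re-aromatises. The C1 stereocentre is set by the substrate: the arene should approach the planar C1 of the half-chair anti to the adjacent C2 benzyloxymethyl group, giving the 1,2-trans, all-equatorial isomer, which is also the thermodynamically preferred one if the arylation is reversible. Site selectivity on ring A (C8a, not C5) rests on the O8–B tether and the blocked C7, site selectivity on guaiacol on the stronger para-directing power of OH over OMe, and chemoselectivity on finishing the ring closure before the Lewis acid is added.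

Step 15
Reactants: 21 tris(benzyl) ether
Product: 22 (1S,2R,3R)-1-(4-hydroxy-3-methoxyphenyl)-2,3-bis(hydroxymethyl)-6-methoxy-1,2,3,4-tetrahydronaphthalene-7,8-diol (tetralin numbering)
Conditions: H2 (1 atm), 10% Pd/C, EtOAc/MeOH, rt
Reagents that add atoms: none
Why: Catalytic hydrogenolysis cleaves the one aryl and the two alkyl benzyl ethers as toluene, and the diarylmethine C1–H bond and the three stereocentres should be inert under these conditions.

Compound list

1 | 5-hydroxyvanillin (3,4-dihydroxy-5-methoxybenzaldehyde) | COc1cc(C=O)cc(O)c1O | starting material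
2 | 4-(benzyloxy)-3-hydroxy-5-methoxybenzaldehyde | COc1cc(C=O)cc(O)c1OCc1ccccc1 | intermediate
3 | 4-(benzyloxy)-3-methoxy-5-(methoxymethoxy)benzaldehyde | COCOc1cc(C=O)cc(OC)c1OCc1ccccc1 | intermediate
4 | dimethyl succinate | COC(=O)CCC(=O)OC | starting material
5 | (E)-4-[4-(benzyloxy)-3-methoxy-5-(methoxymethoxy)phenyl]-3-(methoxycarbonyl)but-3-enoic acid | COC(=O)/C(CC(=O)O)=C/c1cc(OC)c(OCc2ccccc2)c(OCOC)c1 | intermediate
6 | (R)-4-[4-(benzyloxy)-3-methoxy-5-(methoxymethoxy)phenyl]-3-(methoxycarbonyl)butanoic acid | COC(=O)[C@@H](CC(=O)O)Cc1cc(OC)c(OCc2ccccc2)c(OCOC)c1 | intermediate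
7 | (R)-4-[4-(benzyloxy)-3-methoxy-5-(methoxymethoxy)phenyl]-3-(hydroxymethyl)butanoic acid (present as its carboxylate) | OC(=O)C[C@H](CO)Cc1cc(OC)c(OCc2ccccc2)c(OCOC)c1 | intermediate (not isolated)
8 | (R)-4-{[4-(benzyloxy)-3-methoxy-5-(methoxymethoxy)phenyl]methyl}dihydrofuran-2(3H)-one | O=C1C[C@@H](Cc2cc(OC)c(OCc3ccccc3)c(OCOC)c2)CO1 | intermediate (not isolated)
9 | (R)-4-{[4-(benzyloxy)-3-hydroxy-5-methoxyphenyl]methyl}dihydrofuran-2(3H)-one | O=C1C[C@@H](Cc2cc(OC)c(OCc3ccccc3)c(O)c2)CO1 | intermediate
10 | (R)-4-{[3-(allyloxy)-4-(benzyloxy)-5-methoxyphenyl]methyl}dihydrofuran-2(3H)-one | O=C1C[C@@H](Cc2cc(OC)c(OCc3ccccc3)c(OCC=C)c2)CO1 | intermediate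
11 | (3S,4R)-4-{[3-(allyloxy)-4-(benzyloxy)-5-methoxyphenyl]methyl}-3-(hydroxymethyl)dihydrofuran-2(3H)-one (trans) | O=C1[C@H](CO)[C@@H](Cc2cc(OC)c(OCc3ccccc3)c(OCC=C)c2)CO1 | intermediate
12 | (3S,4R)-4-{[3-(allyloxy)-4-(benzyloxy)-5-methoxyphenyl]methyl}-3-[(trityloxy)methyl]dihydrofuran-2(3H)-one | O=C1[C@H](COC(c2ccccc2)(c2ccccc2)c2ccccc2)[C@@H](Cc2cc(OC)c(OCc3ccccc3)c(OCC=C)c2)CO1 | intermediate
13 | (2R,3R)-2-{[3-(allyloxy)-4-(benzyloxy)-5-methoxyphenyl]methyl}-3-[(trityloxy)methyl]butane-1,4-diol | OC[C@H](COC(c1ccccc1)(c1ccccc1)c1ccccc1)[C@H](CO)Cc1cc(OC)c(OCc2ccccc2)c(OCC=C)c1 | intermediate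
14 | (2R,3R)-1-[3-(allyloxy)-4-(benzyloxy)-5-methoxyphenyl]-4-(benzyloxy)-2-[(benzyloxy)methyl]-3-[(trityloxy)methyl]butane (the trityl ether of 15) | C(OC[C@@H](COCc1ccccc1)[C@H](COCc1ccccc1)Cc1cc(OC)c(OCc2ccccc2)c(OCC=C)c1)(c1ccccc1)(c1ccccc1)c1ccccc1 | intermediate
15 | (2S,3R)-4-[3-(allyloxy)-4-(benzyloxy)-5-methoxyphenyl]-2,3-bis[(benzyloxy)methyl]butan-1-ol | OC[C@@H](COCc1ccccc1)[C@H](COCc1ccccc1)Cc1cc(OC)c(OCc2ccccc2)c(OCC=C)c1 | intermediate
16 | (2R,3R)-4-[3-(allyloxy)-4-(benzyloxy)-5-methoxyphenyl]-2,3-bis[(benzyloxy)methyl]butanal | O=C[C@@H](COCc1ccccc1)[C@H](COCc1ccccc1)Cc1cc(OC)c(OCc2ccccc2)c(OCC=C)c1 | intermediate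
17 | (2R,3R)-4-[4-(benzyloxy)-3-hydroxy-5-methoxyphenyl]-2,3-bis[(benzyloxy)methyl]butanal | O=C[C@@H](COCc1ccccc1)[C@H](COCc1ccccc1)Cc1cc(OC)c(OCc2ccccc2)c(O)c1 | intermediate (precursor of the key step)
18 | guaiacol (2-methoxyphenol) | COc1ccccc1O | starting material
19 | cyclic phenylboronate (2-phenyl-1,3,2-dioxaborin across O8 and the C1 oxygen) of (2R,3R)-7-(benzyloxy)-2,3-bis[(benzyloxy)methyl]-6-methoxy-1,2,3,4-tetrahydronaphthalene-1,8-diol, both C1 epimers | COc1cc2C[C@@H](COCc3ccccc3)[C@H](COCc3ccccc3)C3OB(c4ccccc4)Oc(c1OCc1ccccc1)c23 | intermediate (not isolated)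
20 | o-quinone methide, (6R,7R)-2-(benzyloxy)-6,7-bis[(benzyloxy)methyl]-3-methoxy-6,7-dihydro-5H-naphthalen-1-one (C8 carbonyl and C8a=C1 double bond in tetralin numbering; drawn free of boron) | COC1=C(OCc2ccccc2)C(=O)C2=C[C@@H](COCc3ccccc3)[C@H](COCc3ccccc3)CC2=C1 | intermediate (not isolated)
21 | 4-{(1S,2R,3R)-7-(benzyloxy)-2,3-bis[(benzyloxy)methyl]-8-hydroxy-6-methoxy-1,2,3,4-tetrahydronaphthalen-1-yl}-2-methoxyphenol (all-trans) | COc1cc([C@H]2c3c(cc(OC)c(OCc4ccccc4)c3O)C[C@@H](COCc3ccccc3)[C@@H]2COCc2ccccc2)ccc1O | intermediate (product of the key step)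
22 | (1S,2R,3R)-1-(4-hydroxy-3-methoxyphenyl)-2,3-bis(hydroxymethyl)-6-methoxy-1,2,3,4-tetrahydronaphthalene-7,8-diol (tetralin numbering) | COc1cc([C@H]2c3c(cc(OC)c(O)c3O)C[C@@H](CO)[C@@H]2CO)ccc1O | target

Total step count: 15. Longest linear sequence: 15 steps (1 → 22); 4 and 18 are bought.

Steps most likely to fail

Step 14. Several processes can compete with the intended one:
- The aldehyde may enolise before the templated closure, which would lose the C2 configuration or expel benzyl alcohol.
- The quinone methide may shift a hydrogen from C2 to give the 1,2-dihydronaphthalene.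
- Guaiacol may be attacked partly para to its methoxy group.
- Facial selectivity at C1 may be incomplete.

The fallback gives up the double arylation and builds C1 in the classical lactone manner; it sets out from 9 and comes back to the route at 22. Compound 9 is acylated (PivCl, Et3N, DMAP, CH2Cl2) to 2-(benzyloxy)-3-methoxy-5-{[(3R)-5-oxotetrahydrofuran-3-yl]methyl}phenyl pivalate F1. Its lithium enolate (LiN(SiMe3)2, THF, −78 °C) adds to commercial 4-(benzyloxy)-3-methoxybenzaldehyde, trans to the arylmethyl group, to give the aldol adduct F2 as a pair of carbinol epimers. TFA in CH2Cl2 at 0 °C ionises the carbinol and the benzylic cation closes ring B in a Friedel–Crafts cyclisation. Closure is expected at C8a, para to the C6 methoxy group, because the pivalate makes O8 a weak donor towards C5; this gives the all-trans aryltetralin lactone F3. LiAlH4 reduces the lactone and cleaves the pivalate to the tetralin diol F4, and hydrogenolysis of its two benzyl ethers (H2, Pd/C) gives 22.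

Step 7. Monomeric formaldehyde may polymerise before it reaches the enolate, add twice, or the adduct may dehydrate to the α-methylene lactone. The fallback replaces the aldol by an alkylation and changes the protecting group of the C1 arm; it sets out from 10 and comes back at 15. The lithium enolate of 10 is C-alkylated with freshly prepared 4-methoxybenzyl chloromethyl ether, again trans to the arylmethyl group, to give the α-[(4-methoxybenzyloxy)methyl] lactone F5. LiAlH4 gives the diol F6, NaH and BnBr give the bis(benzyl) ether F7, and DDQ in CH2Cl2/pH 7 buffer removes the 4-methoxybenzyl group to give 15.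

Step 13. The β-benzyloxy aldehyde may epimerise at C2 or lose benzyl alcohol while the phenol is being freed, or the palladium catalyst may attack the aldehyde. The fallback moves the deallylation to a stage without an aldehyde and frees the phenol at the end with fluoride; it sets out from 15 and comes back at 17. Deallylation of 15 (Pd(PPh3)4, p-TolSO2Na, AcOH) gives the phenol alcohol F8, and both hydroxyls are silylated (TBSCl, imidazole, DMF) to the bis(silyl) ether F9. PPTS in MeOH cleaves only the primary alkyl silyl ether to give the aryl silyl ether alcohol F10. Dess–Martin oxidation gives the aldehyde F11, and Et3N·3HF in THF at 0 °C removes the aryl silyl group under weakly acidic conditions to give 17.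

Further compounds

F1 | step 14 | 2-(benzyloxy)-3-methoxy-5-{[(3R)-5-oxotetrahydrofuran-3-yl]methyl}phenyl pivalate | O=C1C[C@@H](Cc2cc(OC)c(OCc3ccccc3)c(OC(=O)C(C)(C)C)c2)CO1
F2 | step 14 | (3S,4R)-3-{[4-(benzyloxy)-3-methoxyphenyl](hydroxy)methyl} derivative of F1 (trans; carbinol epimers) | O=C1[C@H](C(O)c2ccc(OCc3ccccc3)c(OC)c2)[C@@H](Cc2cc(OC)c(OCc3ccccc3)c(OC(=O)C(C)(C)C)c2)CO1
F3 | step 14 | all-trans aryltetralin γ-lactone, (1S,2R,3R) in tetralin numbering: lactone carbonyl on C2, lactone CH2O on C3, O8 pivalate, O7 and guaiacyl oxygen benzylated | COc1cc([C@H]2c3c(cc(OC)c(OCc4ccccc4)c3OC(=O)C(C)(C)C)C[C@H]3COC(=O)[C@H]23)ccc1OCc1ccccc1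
F4 | step 14 | (1S,2R,3R)-7-(benzyloxy)-1-[4-(benzyloxy)-3-methoxyphenyl]-2,3-bis(hydroxymethyl)-6-methoxy-1,2,3,4-tetrahydronaphthalen-8-ol | COc1cc([C@H]2c3c(cc(OC)c(OCc4ccccc4)c3O)C[C@@H](CO)[C@@H]2CO)ccc1OCc1ccccc1
F5 | step 7 | (3S,4R)-4-{[3-(allyloxy)-4-(benzyloxy)-5-methoxyphenyl]methyl}-3-{[(4-methoxybenzyl)oxy]methyl}dihydrofuran-2(3H)-one | O=C1[C@H](COCc2ccc(OC)cc2)[C@@H](Cc2cc(OC)c(OCc3ccccc3)c(OCC=C)c2)CO1
F6 | step 7 | (2R,3R)-2-{[3-(allyloxy)-4-(benzyloxy)-5-methoxyphenyl]methyl}-3-{[(4-methoxybenzyl)oxy]methyl}butane-1,4-diol | OC[C@H](COCc1ccc(OC)cc1)[C@H](CO)Cc1cc(OC)c(OCc2ccccc2)c(OCC=C)c1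
F7 | step 7 | 4-methoxybenzyl ether of 15 | COc1ccc(COC[C@@H](COCc2ccccc2)[C@H](COCc2ccccc2)Cc2cc(OC)c(OCc3ccccc3)c(OCC=C)c2)cc1
F8 | step 13 | (2S,3R)-4-[4-(benzyloxy)-3-hydroxy-5-methoxyphenyl]-2,3-bis[(benzyloxy)methyl]butan-1-ol | OC[C@@H](COCc1ccccc1)[C@H](COCc1ccccc1)Cc1cc(OC)c(OCc2ccccc2)c(O)c1
F9 | step 13 | bis(tert-butyldimethylsilyl) ether of F8 (primary alkyl and aryl oxygen) | CC(C)(C)[Si](C)(C)OC[C@@H](COCc1ccccc1)[C@H](COCc1ccccc1)Cc1cc(OC)c(OCc2ccccc2)c(O[Si](C)(C)C(C)(C)C)c1
F10 | step 13 | aryl tert-butyldimethylsilyl ether of F8 with free primary alcohol | OC[C@@H](COCc1ccccc1)[C@H](COCc1ccccc1)Cc1cc(OC)c(OCc2ccccc2)c(O[Si](C)(C)C(C)(C)C)c1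
F11 | step 13 | aryl tert-butyldimethylsilyl ether of 17 | O=C[C@@H](COCc1ccccc1)[C@H](COCc1ccccc1)Cc1cc(OC)c(OCc2ccccc2)c(O[Si](C)(C)C(C)(C)C)c1
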